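**Retrosynthetic overview**
1. Target 22 is (2S)-6-[(2R)-lavandulyl]-5,7,2',4',6'-pentahydroxyflavanone; its C4 ketone is taken back to the CH2 of a flavan (DDQ/water, then Dess–Martin oxidation), and four MOM ethers plus one acetate are removed last by acid.
2. The strategy rests on ring C (O1, C2, C3, C4, C4a, C8a): cutting O1–C2 and C3–C4 leaves O1–C8a–C4a–C4 as an ortho-quinone methide of ring A and C2–C3 as the vinyl group of a ring B styrene, whose free 2'-hydroxyl (present in the target) is the handle for a chiral phosphoric acid.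
3. Ring A piece: phloroglucinol → symmetric 4-lavandulyl-3,5-bis(MOM-oxy)phenol (ortho-lithiation/iodination, then Negishi coupling with the zinc reagent from lipase-resolved (S)-lavandulol) → ortho-formylation and reduction → salicyl alcohol 13.
4. Ring B piece: 2,4,6-trihydroxybenzaldehyde → bis-MOM ether → Wittig methylenation → hydroxystyrene 16.
5. Rings A and B are bought as aromatics; ring C is the only ring formed (step 12), which also sets C2; the lavandulyl centre comes from the resolved alcohol.

Key step: step 12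

Abbreviations: MOM = methoxymethyl; TIPS = tri(propan-2-yl)silyl; TBS = tert-butyldimethylsilyl; lavandulyl = 5-methyl-2-(prop-1-en-2-yl)hex-4-en-1-yl.

Assumption: the lipase is taken to acylate (R)-lavandulol faster; if this sense proves opposite on a trial run, the (S)-acetate is methanolysed to 2. The phosphoric acid enantiomer that furnishes (2S) on a trial run is the one used.

**Route**

Step 1
Reactants: 1 racemic lavandulol
Product: 2 (S)-lavandulol [(2S)-5-methyl-2-(prop-1-en-2-yl)hex-4-en-1-ol]
Conditions: Novozym 435 (immobilised Candida antarctica lipase B), vinyl acetate, hexane, rt, run to about 60% conversion; chromatography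
Reagents that add atoms: none
Why: Lipase-catalysed kinetic resolution by transesterification should acylate the (R)-alcohol faster, so that running past half conversion leaves (S)-lavandulol, the enantiomer that maps onto the (R)-lavandulyl group of the target, in high enantiomeric purity (to be checked by chiral GC and repeated if needed).

Step 2
Reactants: 2 (S)-lavandulol
Product: 3 (S)-lavandulyl iodide [(5S)-6-iodo-2-methyl-5-(prop-1-en-2-yl)hex-2-ene]
Conditions: I2, PPh3, imidazole, CH2Cl2, 0 °C to rt, dark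
Reagents that add atoms: iodine, [I][I]
Why: Appel iodination displaces the activated primary hydroxyl by SN2 at CH2 and touches neither the adjacent stereocentre nor the two alkenes.

Step 3
Reactants: 4 phloroglucinol
Product: 5 3,5-bis(methoxymethoxy)phenol
Conditions: MOMCl (2.0 equiv), i-Pr2NEt, DMF/CH2Cl2, 0 °C to rt; chromatography
Reagents that add atoms: chloromethyl methyl ether, COCCl
Why: O-alkylation of the phenol with MOMCl at two equivalents should make the bis-ether the main component of a statistical mixture, from which mono- and tris-ethers are separated and recycled.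

Step 4
Reactants: 5 3,5-bis(methoxymethoxy)phenol
Product: 6 [3,5-bis(methoxymethoxy)phenoxy]tri(propan-2-yl)silane
Conditions: TIPSCl, imidazole, DMF, rt
Reagents that add atoms: chlorotri(propan-2-yl)silane, CC(C)[Si](Cl)(C(C)C)C(C)C
Why: Silylation of the remaining phenol gives a bulky ether that is a poor metalation director and shields its two neighbours, which fixes the site of the lithiation that follows.

Step 5
Reactants: 6 [3,5-bis(methoxymethoxy)phenoxy]tri(propan-2-yl)silane
Product: 8 [4-iodo-3,5-bis(methoxymethoxy)phenoxy]tri(propan-2-yl)silane, via aryllithium 7 (not isolated)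
Conditions: n-BuLi (1.1 equiv), THF, 0 °C; then I2, −78 °C to rt
Reagents that add atoms: iodine, [I][I]
Why: Directed ortho-metalation, in which the two MOM ethers cooperatively guide lithium to the carbon between them (para to the silyl ether), followed by iodine quench gives the symmetric aryl iodide.

Step 6
Reactants: 3 (S)-lavandulyl iodide; 8 [4-iodo-3,5-bis(methoxymethoxy)phenoxy]tri(propan-2-yl)silane
Product: 10 {4-[(2R)-lavandulyl]-3,5-bis(methoxymethoxy)phenoxy}tri(propan-2-yl)silane, via lavandulylzinc iodide 9 (not isolated)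
Conditions: 3, zinc dust (activated with 1,2-dibromoethane and Me3SiCl), LiCl, THF, 40 °C; then 8, Pd(OAc)2 (3 mol %), 2-dicyclohexylphosphino-2',6'-dimethoxybiphenyl (SPhos, 6 mol %), THF, rt to 45 °C
Reagents that add atoms: none
Why: Negishi sp3–sp2 coupling, with zinc insertion into the primary C–I bond and palladium catalysis by a bulky biarylphosphine (fast reductive elimination, little beta-hydride elimination), should join the lavandulyl CH2 to the iodinated carbon with the neighbouring stereocentre untouched, since no bond to it is made or broken.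

Step 7
Reactants: 10 {4-[(2R)-lavandulyl]-3,5-bis(methoxymethoxy)phenoxy}tri(propan-2-yl)silane
Product: 11 4-[(2R)-lavandulyl]-3,5-bis(methoxymethoxy)phenol
Conditions: TBAF, THF, 0 °C
Reagents that add atoms: none
Why: Fluoride cleavage of the aryl silyl ether frees the phenol para to the lavandulyl group while MOM ethers and alkenes are inert.

Step 8
Reactants: 11 4-[(2R)-lavandulyl]-3,5-bis(methoxymethoxy)phenol
Product: 12 2-hydroxy-5-[(2R)-lavandulyl]-4,6-bis(methoxymethoxy)benzaldehyde
Conditions: MgCl2, Et3N, paraformaldehyde, MeCN, 70 °C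
Reagents that add atoms: paraformaldehyde (as formaldehyde), C=O
Why: Magnesium-mediated ortho-formylation of a phenol (Casnati–Skattebøl reaction) delivers formaldehyde from the magnesium phenoxide to the ortho carbon, and because the two free ring positions are equivalent only one salicylaldehyde can form.

Step 9
Reactants: 12 2-hydroxy-5-[(2R)-lavandulyl]-4,6-bis(methoxymethoxy)benzaldehyde
Product: 13 2-(hydroxymethyl)-4-[(2R)-lavandulyl]-3,5-bis(methoxymethoxy)phenol
Conditions: NaBH4, THF/MeOH, 0 °C; pH 7 work-up, used crude at once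
Reagents that add atoms: none
Why: Borohydride reduction of the aldehyde gives the primary salicyl alcohol, which is electron-rich and acid-labile and is therefore not exposed to silica.

Step 10
Reactants: 14 2,4,6-trihydroxybenzaldehyde
Product: 15 2-hydroxy-4,6-bis(methoxymethoxy)benzaldehyde
Conditions: MOMCl (2.1 equiv), i-Pr2NEt, CH2Cl2, 0 °C to rt
Reagents that add atoms: chloromethyl methyl ether, COCCl
Why: Selective O-alkylation leaves free the one hydroxyl that is hydrogen-bonded to the formyl group, since it is the least nucleophilic of the three.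

Step 11
Reactants: 15 2-hydroxy-4,6-bis(methoxymethoxy)benzaldehyde
Product: 16 2-ethenyl-3,5-bis(methoxymethoxy)phenol
Conditions: Ph3PCH3Br (2.5 equiv), KOt-Bu (2.5 equiv), THF, 0 °C to rt; stored cold, used fresh
Reagents that add atoms: methyltriphenylphosphonium bromide, C[P+](c1ccccc1)(c1ccccc1)c1ccccc1.[Br-]
Why: Wittig methylenation with excess ylide (one equivalent is consumed in deprotonating the phenol) converts the aldehyde into the vinyl group without protecting the hydroxyl that the key step needs.

Step 12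
Reactants: 13 2-(hydroxymethyl)-4-[(2R)-lavandulyl]-3,5-bis(methoxymethoxy)phenol; 16 2-ethenyl-3,5-bis(methoxymethoxy)phenol
Product: 18 2-{(2S)-6-[(2R)-lavandulyl]-5,7-bis(methoxymethoxy)-3,4-dihydro-2H-chromen-2-yl}-3,5-bis(methoxymethoxy)phenol, via ortho-quinone methide 17 (not isolated)
Conditions: 3,3'-bis(2,4,6-triisopropylphenyl)-1,1'-binaphthyl-2,2'-diyl hydrogen phosphate (10 mol %, whichever hand gives 2S), 4 Å molecular sieves, toluene, −10 °C to rt, slow addition of 13 to 16 (1.5 equiv)
Reagents that add atoms: none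
Why: Proposed new method: the phosphoric acid should protonate the benzylic hydroxyl of 13 and expel water to give methide 17, which the two MOM-oxy donors make accessible even without a carbinol substituent, and then hold 17 (P–OH to the methide oxygen) and styrene 16 (P=O to its free ortho-hydroxyl) in one chiral hydrogen-bonded assembly. The closest known reaction type is the chiral phosphoric acid-catalysed oxa-[4+2] cycloaddition of aryl-substituted ortho-quinone methides, made from secondary ortho-hydroxybenzyl alcohols, with ortho-hydroxystyrenes to give 2,4-diarylchromans; here the methide carbon is an unsubstituted CH2, which is the untested element. Ring C closes in an intermolecular, concerted but asynchronous inverse-electron-demand [4π+2π] mode, the C4–C3 bond leading and the O1–C2 bond following (in the stepwise limit, a 6-exo-trig capture of the ring B benzylic cation by the ring A oxygen). C2 is the only new stereocentre and its (S) configuration is set by the catalyst, whose two-point hydrogen bonding exposes one face of the styrene CH; the remote (R)-lavandulyl centre is too far away to interfere. The step needs regioselectivity (O1 to C2, C4 to C3), secured by matching the electrophilic methide CH2 with the nucleophilic styrene terminus and by the single free phenol of 13, which allows only one methide; it also needs chemoselectivity over methide oligomerisation and styrene dimerisation, secured by slow addition of 13 to excess 16 over sieves at low temperature.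

Step 13
Reactants: 18 2-{(2S)-6-[(2R)-lavandulyl]-5,7-bis(methoxymethoxy)-3,4-dihydro-2H-chromen-2-yl}-3,5-bis(methoxymethoxy)phenol
Product: 19 2-{(2S)-6-[(2R)-lavandulyl]-5,7-bis(methoxymethoxy)-3,4-dihydro-2H-chromen-2-yl}-3,5-bis(methoxymethoxy)phenyl acetate
Conditions: Ac2O, pyridine, 4-(dimethylamino)pyridine (cat.), CH2Cl2, rt
Reagents that add atoms: acetic anhydride, CC(=O)OC(C)=O
Why: Acylation of the only free phenol protects it and lowers the electron density of ring B before the oxidation, so that it can neither be oxidised nor trap a C4 cation.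

Step 14
Reactants: 19 2-{(2S)-6-[(2R)-lavandulyl]-5,7-bis(methoxymethoxy)-3,4-dihydro-2H-chromen-2-yl}-3,5-bis(methoxymethoxy)phenyl acetate
Product: 20 2-{(2S)-4-hydroxy-6-[(2R)-lavandulyl]-5,7-bis(methoxymethoxy)-3,4-dihydro-2H-chromen-2-yl}-3,5-bis(methoxymethoxy)phenyl acetate (both C4 epimers)
Conditions: DDQ (1.3 equiv), CH2Cl2/pH 7 phosphate buffer (10:1), 0 °C
Reagents that add atoms: water, O
Why: DDQ benzylic oxidation by hydride abstraction, as practised at C4 of 5,7-dioxygenated flavans, should take the C4–H bond that lies parallel to the ring A pi system and gives a cation stabilised by three oxygens and trapped by water, whereas C2–H sits on an acetylated, twisted ring B and the lavandulyl CH2 is flanked by two ortho substituents (any ketone 21 formed by further oxidation is carried along).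

Step 15
Reactants: 20 2-{(2S)-4-hydroxy-6-[(2R)-lavandulyl]-5,7-bis(methoxymethoxy)-3,4-dihydro-2H-chromen-2-yl}-3,5-bis(methoxymethoxy)phenyl acetate
Product: 21 2-{(2S)-6-[(2R)-lavandulyl]-5,7-bis(methoxymethoxy)-4-oxo-3,4-dihydro-2H-chromen-2-yl}-3,5-bis(methoxymethoxy)phenyl acetate
Conditions: Dess–Martin periodinane, NaHCO3, CH2Cl2, 0 °C to rt
Reagents that add atoms: none
Why: Dess–Martin oxidation of the secondary benzylic alcohol under buffered, non-basic conditions gives the ketone from either C4 epimer without opening ring C.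

Step 16
Reactants: 21 2-{(2S)-6-[(2R)-lavandulyl]-5,7-bis(methoxymethoxy)-4-oxo-3,4-dihydro-2H-chromen-2-yl}-3,5-bis(methoxymethoxy)phenyl acetate
Product: 22 (2S)-5,7-dihydroxy-6-[(2R)-5-methyl-2-(prop-1-en-2-yl)hex-4-en-1-yl]-2-(2,4,6-trihydroxyphenyl)-2,3-dihydro-4H-chromen-4-one
Conditions: HCl in MeOH (1.25 M), THF co-solvent, 0 °C to rt, argon, stopped as soon as conversion is complete
Reagents that add atoms: none
Why: Acid-catalysed methanolysis cleaves the four MOM acetals and transesterifies the aryl acetate in one operation, under conditions in which prenyl-type alkenes next to phenols usually survive and which avoid the base-promoted ring opening that would epimerise C2.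

**Compound list**
1 | racemic lavandulol [5-methyl-2-(prop-1-en-2-yl)hex-4-en-1-ol] | C=C(C)C(CO)CC=C(C)C | starting material
2 | (S)-lavandulol | C=C(C)[C@H](CC=C(C)C)CO | intermediate
3 | (S)-lavandulyl iodide | C=C(C)[C@H](CC=C(C)C)CI | intermediate
4 | phloroglucinol | Oc1cc(O)cc(O)c1 | starting material
5 | 3,5-bis(methoxymethoxy)phenol | COCOc1cc(O)cc(OCOC)c1 | intermediate
6 | [3,5-bis(methoxymethoxy)phenoxy]tri(propan-2-yl)silane | COCOc1cc(O[Si](C(C)C)(C(C)C)C(C)C)cc(OCOC)c1 | intermediate
7 | [2,6-bis(methoxymethoxy)-4-{[tri(propan-2-yl)silyl]oxy}phenyl]lithium | [Li]c1c(OCOC)cc(O[Si](C(C)C)(C(C)C)C(C)C)cc1OCOC | intermediate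
8 | [4-iodo-3,5-bis(methoxymethoxy)phenoxy]tri(propan-2-yl)silane | COCOc1cc(O[Si](C(C)C)(C(C)C)C(C)C)cc(OCOC)c1I | intermediate
9 | [(2S)-5-methyl-2-(prop-1-en-2-yl)hex-4-en-1-yl]zinc iodide | C=C(C)[C@H](CC=C(C)C)C[Zn]I | intermediate
10 | {4-[(2R)-lavandulyl]-3,5-bis(methoxymethoxy)phenoxy}tri(propan-2-yl)silane | C=C(C)[C@H](CC=C(C)C)Cc1c(OCOC)cc(O[Si](C(C)C)(C(C)C)C(C)C)cc1OCOC | intermediate
11 | 4-[(2R)-lavandulyl]-3,5-bis(methoxymethoxy)phenol | C=C(C)[C@H](CC=C(C)C)Cc1c(OCOC)cc(O)cc1OCOC | intermediate
12 | 2-hydroxy-5-[(2R)-lavandulyl]-4,6-bis(methoxymethoxy)benzaldehyde | C=C(C)[C@H](CC=C(C)C)Cc1c(OCOC)cc(O)c(C=O)c1OCOC | intermediate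
13 | 2-(hydroxymethyl)-4-[(2R)-lavandulyl]-3,5-bis(methoxymethoxy)phenol | C=C(C)[C@H](CC=C(C)C)Cc1c(OCOC)cc(O)c(CO)c1OCOC | intermediate
14 | 2,4,6-trihydroxybenzaldehyde | O=Cc1c(O)cc(O)cc1O | starting material
15 | 2-hydroxy-4,6-bis(methoxymethoxy)benzaldehyde | COCOc1cc(O)c(C=O)c(OCOC)c1 | intermediate
16 | 2-ethenyl-3,5-bis(methoxymethoxy)phenol | C=Cc1c(O)cc(OCOC)cc1OCOC | intermediate
17 | 4-[(2R)-lavandulyl]-3,5-bis(methoxymethoxy)-6-methylidenecyclohexa-2,4-dien-1-one | C=C(C)[C@H](CC=C(C)C)CC1=C(OCOC)C(=C)C(=O)C=C1OCOC | intermediate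
18 | 2-{(2S)-6-[(2R)-lavandulyl]-5,7-bis(methoxymethoxy)-3,4-dihydro-2H-chromen-2-yl}-3,5-bis(methoxymethoxy)phenol | C=C(C)[C@H](CC=C(C)C)Cc1c(OCOC)cc2c(c1OCOC)CC[C@@H](c1c(O)cc(OCOC)cc1OCOC)O2 | intermediate
19 | 2-{(2S)-6-[(2R)-lavandulyl]-5,7-bis(methoxymethoxy)-3,4-dihydro-2H-chromen-2-yl}-3,5-bis(methoxymethoxy)phenyl acetate | C=C(C)[C@H](CC=C(C)C)Cc1c(OCOC)cc2c(c1OCOC)CC[C@@H](c1c(OC(C)=O)cc(OCOC)cc1OCOC)O2 | intermediate
20 | 2-{(2S)-4-hydroxy-6-[(2R)-lavandulyl]-5,7-bis(methoxymethoxy)-3,4-dihydro-2H-chromen-2-yl}-3,5-bis(methoxymethoxy)phenyl acetate (C4 epimers) | C=C(C)[C@H](CC=C(C)C)Cc1c(OCOC)cc2c(c1OCOC)C(O)C[C@@H](c1c(OC(C)=O)cc(OCOC)cc1OCOC)O2 | intermediate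
21 | 2-{(2S)-6-[(2R)-lavandulyl]-5,7-bis(methoxymethoxy)-4-oxo-3,4-dihydro-2H-chromen-2-yl}-3,5-bis(methoxymethoxy)phenyl acetate | C=C(C)[C@H](CC=C(C)C)Cc1c(OCOC)cc2c(c1OCOC)C(=O)C[C@@H](c1c(OC(C)=O)cc(OCOC)cc1OCOC)O2 | intermediate
22 | (2S)-5,7-dihydroxy-6-[(2R)-5-methyl-2-(prop-1-en-2-yl)hex-4-en-1-yl]-2-(2,4,6-trihydroxyphenyl)-2,3-dihydro-4H-chromen-4-one | C=C(C)[C@H](CC=C(C)C)Cc1c(O)cc2c(c1O)C(=O)C[C@@H](c1c(O)cc(O)cc1O)O2 | target

**Step count**
Total steps: 16. Longest linear sequence: 12 steps (phloroglucinol 4 to 22 through steps 3–9 and 12–16).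

**Steps most likely to fail**

Step 12 (proposed new method). What may go wrong: oligomerisation of the unsubstituted methide, or acid-induced dimerisation of the styrene, may outrun the cross-cycloaddition; facial discrimination may be weak because the methide offers the catalyst no aryl group to grip; the acid may also strip MOM groups. The fallback uses known chemistry, sets out from phenol 11 and styrene 16, and comes back at flavan 18. A Mannich reaction of 11 (aqueous formaldehyde, dimethylamine, EtOH, rt) at the only free ortho position should give 2-[(dimethylamino)methyl]-4-[(2R)-lavandulyl]-3,5-bis(methoxymethoxy)phenol F1. Heating F1 with 16 in toluene or chlorobenzene at 110–130 °C expels dimethylamine and generates the same methide 17 under neutral conditions. Its thermal hetero-Diels–Alder reaction with the styrene, the classical non-catalysed path from phenolic Mannich bases to flavans, should give the C2-epimeric flavan mixture F2. The epimers are diastereomers because of the lavandulyl centre and are separated by preparative HPLC (chiral stationary phase if needed); the (2S) epimer is 18.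

Step 14. What may go wrong: hydride abstraction at the wrong C–H bond (C2–H, or the lavandulyl benzylic CH2), or over-oxidation through the flav-3-ene. The fallback brings C4 in as a carbonyl and needs no C–H oxidation; it sets out from aldehydes 12 and 15 and comes back at target 22. Addition of MeMgBr (excess, THF, 0 °C) to 12 gives 2-(1-hydroxyethyl)-4-[(2R)-lavandulyl]-3,5-bis(methoxymethoxy)phenol F3, and MnO2 in CH2Cl2 oxidises it to 1-{2-hydroxy-5-[(2R)-lavandulyl]-4,6-bis(methoxymethoxy)phenyl}ethanone F4. Aldehyde 15 is capped (MOMCl, NaH, DMF) as 2,4,6-tris(methoxymethoxy)benzaldehyde F5. Claisen–Schmidt condensation of F4 with F5 (KOH, EtOH/water, rt) gives the (E)-chalcone 1-{2-hydroxy-5-[(2R)-lavandulyl]-4,6-bis(methoxymethoxy)phenyl}-3-[2,4,6-tris(methoxymethoxy)phenyl]prop-2-en-1-one F6. Oxa-Michael cyclisation (NaOAc, EtOH, reflux) gives the C2-epimeric penta-MOM flavanone mixture F7. Preparative HPLC isolates the (2S)-penta-MOM flavanone F8, and the other epimer is recycled through the chalcone. Methanolic HCl as in step 16 then gives 22.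

Step 16. What may go wrong: acid-promoted reversible opening of ring C of the ketone while the last MOM ethers are being cleaved erodes C2, and on reclosure through the other ortho oxygen moves the lavandulyl group from C6 to C8. The fallback changes the protecting-group regime before the ketone exists; it sets out from flavan 18 and comes back at target 22. Methanolic HCl on 18, where no enolisable ketone can open ring C, gives the pentaphenol (2S)-6-[(2R)-lavandulyl]-2-(2,4,6-trihydroxyphenyl)chromane-5,7-diol F9. Silylation (TBSCl, imidazole, DMF, 40 °C) gives the penta-TBS flavan F10. DDQ in wet CH2Cl2 and Dess–Martin oxidation, as in steps 14 and 15, give the penta-TBS flavan-4-ol F11 and then the penta-TBS flavanone F12. Buffered fluoride (HF·pyridine with excess pyridine, THF, 0 °C) then frees all five phenols at near-neutral pH to give 22.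

**Further compounds**
F1 | step 12 | 2-[(dimethylamino)methyl]-4-[(2R)-lavandulyl]-3,5-bis(methoxymethoxy)phenol | C=C(C)[C@H](CC=C(C)C)Cc1c(OCOC)cc(O)c(CN(C)C)c1OCOC
F2 | step 12 | C2-epimeric flavan mixture [2-{6-[(2R)-lavandulyl]-5,7-bis(methoxymethoxy)-3,4-dihydro-2H-chromen-2-yl}-3,5-bis(methoxymethoxy)phenol] | C=C(C)[C@H](CC=C(C)C)Cc1c(OCOC)cc2c(c1OCOC)CCC(c1c(O)cc(OCOC)cc1OCOC)O2
F3 | step 14 | 2-(1-hydroxyethyl)-4-[(2R)-lavandulyl]-3,5-bis(methoxymethoxy)phenol | C=C(C)[C@H](CC=C(C)C)Cc1c(OCOC)cc(O)c(C(C)O)c1OCOC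
F4 | step 14 | 1-{2-hydroxy-5-[(2R)-lavandulyl]-4,6-bis(methoxymethoxy)phenyl}ethanone | C=C(C)[C@H](CC=C(C)C)Cc1c(OCOC)cc(O)c(C(C)=O)c1OCOC
F5 | step 14 | 2,4,6-tris(methoxymethoxy)benzaldehyde | COCOc1cc(OCOC)c(C=O)c(OCOC)c1
F6 | step 14 | (E)-1-{2-hydroxy-5-[(2R)-lavandulyl]-4,6-bis(methoxymethoxy)phenyl}-3-[2,4,6-tris(methoxymethoxy)phenyl]prop-2-en-1-one | C=C(C)[C@H](CC=C(C)C)Cc1c(OCOC)cc(O)c(C(=O)/C=C/c2c(OCOC)cc(OCOC)cc2OCOC)c1OCOC
F7 | step 14 | C2-epimeric penta-MOM flavanone mixture [6-[(2R)-lavandulyl]-5,7-bis(methoxymethoxy)-2-[2,4,6-tris(methoxymethoxy)phenyl]chroman-4-one] | C=C(C)[C@H](CC=C(C)C)Cc1c(OCOC)cc2c(c1OCOC)C(=O)CC(c1c(OCOC)cc(OCOC)cc1OCOC)O2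
F8 | step 14 | (2S)-6-[(2R)-lavandulyl]-5,7-bis(methoxymethoxy)-2-[2,4,6-tris(methoxymethoxy)phenyl]chroman-4-one | C=C(C)[C@H](CC=C(C)C)Cc1c(OCOC)cc2c(c1OCOC)C(=O)C[C@@H](c1c(OCOC)cc(OCOC)cc1OCOC)O2
F9 | step 16 | (2S)-6-[(2R)-lavandulyl]-2-(2,4,6-trihydroxyphenyl)chromane-5,7-diol | C=C(C)[C@H](CC=C(C)C)Cc1c(O)cc2c(c1O)CC[C@@H](c1c(O)cc(O)cc1O)O2
F10 | step 16 | penta-TBS flavan [(2S)-5,7-bis(TBS-oxy)-6-[(2R)-lavandulyl]-2-[2,4,6-tris(TBS-oxy)phenyl]chromane] | C=C(C)[C@H](CC=C(C)C)Cc1c(O[Si](C)(C)C(C)(C)C)cc2c(c1O[Si](C)(C)C(C)(C)C)CC[C@@H](c1c(O[Si](C)(C)C(C)(C)C)cc(O[Si](C)(C)C(C)(C)C)cc1O[Si](C)(C)C(C)(C)C)O2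
F11 | step 16 | penta-TBS flavan-4-ol [(2S)-5,7-bis(TBS-oxy)-6-[(2R)-lavandulyl]-2-[2,4,6-tris(TBS-oxy)phenyl]chroman-4-ol, C4 epimers] | C=C(C)[C@H](CC=C(C)C)Cc1c(O[Si](C)(C)C(C)(C)C)cc2c(c1O[Si](C)(C)C(C)(C)C)C(O)C[C@@H](c1c(O[Si](C)(C)C(C)(C)C)cc(O[Si](C)(C)C(C)(C)C)cc1O[Si](C)(C)C(C)(C)C)O2
F12 | step 16 | penta-TBS flavanone [(2S)-5,7-bis(TBS-oxy)-6-[(2R)-lavandulyl]-2-[2,4,6-tris(TBS-oxy)phenyl]chroman-4-one] | C=C(C)[C@H](CC=C(C)C)Cc1c(O[Si](C)(C)C(C)(C)C)cc2c(c1O[Si](C)(C)C(C)(C)C)C(=O)C[C@@H](c1c(O[Si](C)(C)C(C)(C)C)cc(O[Si](C)(C)C(C)(C)C)cc1O[Si](C)(C)C(C)(C)C)O2
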